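**The charge.** A small charge of starting material, 0.056 M, meets as much protic impurity, 0.0560 M, so the impurity falls while it competes.

    starting material → decomposition product (k1 = 2.41 × 10⁻⁶ s⁻¹)
    intermediate ⇌ isomer of the product (K2 = 2.90, k2 = 8.41 × 10⁻⁴ s⁻¹)
    starting material → intermediate (k3 = 0.00144 s⁻¹)
    intermediate ⇌ target (K4 = 2.8, k4 = 0.00186 s⁻¹)
    starting material + protic impurity → quenched substrate (k5 = 0.0197 M⁻¹ s⁻¹)

the same everywhere: protic impurity 0.0560 M
- dawn: starting material 0.056 M; time 80 min; everything together in a closed stirred flask, run for 80 min
- summer: starting material 0.056 M; time 80 min; a tube with plug flow, the mixed feed as stated, residence time 80 min
- dusk: starting material 0.056 M; a single well-mixed tank run continuously and read at steady state, 80 min in it on average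
- spring: starting material 0.056 M (fed, over 40.0 min); time 80 min; all but starting material at the start; starting material goes in evenly over 40.0 min, the run ends at 80 min

- the stated concentrations are those of everything mixed, before any reaction; amounts are the same in each set-up
- the feed brings no volume worth counting
- run time (dawn): 80 min

- the set-up with the highest amount of target at the outlet or at the end, in percent of the starting material put in ("none" if the first two lie within 2 percentage points) (dawn / summer / dusk / spring / none)
- amount of target at the outlet or at the end, in percent of the starting material put in, dawn
- amount of target at the outlet or at the end, in percent of the starting material put in, summer
- amount of target at the outlet or at the end, in percent of the starting material put in, dusk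
- amount of target at the outlet or at the end, in percent of the starting material put in, spring

**First share.** Let f be the fraction of starting material that reaches the intermediate: the constant of that step over the sum of the constants leading away, with the quench constant multiplied by the impurity. Starting material has a half-life of 8.0 min by the step to intermediate alone and, at charged impurity, 10 min by the quench alone, while by decomposition alone it is 80 h, far longer than either. Holding the impurity constant, the pseudo-first-order view, gives 0.566.

**The objection.** The impurity does not stay constant: each quench spends one impurity. Putting the first answer back, the mean of the impurity's start and end is 0.0438 M, and the share becomes 0.624. A second round gives a mean of 0.0455 M and a share of 0.616. This value is the branch share f, the fraction of the charge that enters the intermediate.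

**Slow feeding.** Dosing might seem to change this. But the impurity spent follows the amount of starting material reacted, not the clock, so f serves dawn, summer and spring alike. The tank in dusk differs: it holds impurity near the outlet value, 0.0345 M, and at that level about 8.94% of the charge leaves unreacted, a loss set against a share of 0.679 of what does react, above f.

**Target's part.** At equilibrium, target takes 0.418 of the pool of intermediate, target and isomer of the product, which gives 25.7% of the charge. Yet the pool may not be at equilibrium by 80 min: the intermediate's half-life by the forward step to target alone is 6.2 min, shorter than the 14 min by the forward step to the isomer alone. So 25.7% is a first estimate for dawn and summer, which run the same course, and target there may stand a little above it. Spring, with later intermediate, should stand slightly higher; this reckoning puts no number on that gap and leans towards none.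

**The result.** The forecast gave 27.8% for dawn, 27.8% for summer, 26.5% for dusk and 29% for spring, with the call none, holding that “Slow feeding leaves the same split against the impurity”. The simulation gives 27.9%, 27.9%, 26.5% and 29.1%, in the same order. Spring leads dawn by 1.2 percentage points, inside the margin of 2 points, so the answer is none.

**Share at work.** In dawn, target, isomer of the product and intermediate together read 62.1% of the charge, beside 61.6% from the branch share. In spring, striking out the quench lifts target from 29.1% to 46.7%; the quench is a part of the shortfall, acting together with the reverse step from target to intermediate. Those two spring figures stand in a ratio of 0.623, against a branch share of 0.616.

The constants stand for no real mixture; the run is a simulation.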